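**Strategy.** The route rests on one disconnection of the lavandulyl chain: C8–C1'' and C2''–C8'' are formed together. A palladium-induced 1,2-metallate shift joins the C8 bromide of ring A, a vinyl unit (C1''–C2'') and an isopropenyl group, sets C2'' and leaves boron on C2'' as the handle for C3''–C7''. The feature exploited is the array C8–C1''H2–C2''H(isopropenyl) on ring A, an arene and an alkenyl group on adjacent carbons of an ethane unit. The bromide precursor carries two different acetals, methoxymethyl on O5 and 1-ethoxyethyl on O8a, so that later only O8a can be freed to close ring C.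

Key step: step 4

Remark: ring A atoms carry flavanone numbers (O1, C4a, C5–C8, C8a) from the start; the side chain carries double-primed numbers.
Remark: the acetal carbon of the 1-ethoxyethyl group is stereogenic, so compounds 4, 9–11, 14–16, 20 and 21 are handled as two epimers at that carbon (left undefined in the SMILES); it is lost in step 9.
Remark: which antipode of the ferrocene ligand gives (R)-9 is assumed and to be confirmed on the first run; the other form is equally available. Which cinchona pseudoenantiomer gives (2S)-23 is to be fixed on the first run; both are equally available.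

**Step 1**
Reactants: 1 5-methoxyresorcinol
Product: 2 4-bromo-5-methoxybenzene-1,3-diol
Conditions: NBS (1.0 equiv), THF, −78 °C → 0 °C
Reagents that add atoms: N-bromosuccinimide, O=C1CCC(=O)N1Br
Why: Electrophilic aromatic bromination of the activated resorcinol should take place at C4, para to one hydroxyl and ortho to the other, since the site between the two hydroxyls is more crowded; one equivalent at low temperature limits dibromination.

**Step 2**
Reactants: 2 4-bromo-5-methoxybenzene-1,3-diol
Product: 3 2-bromo-3-methoxy-5-(methoxymethoxy)phenol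
Conditions: NaH (2.2 equiv), DMF, 0 °C; MOMCl (1.0 equiv), −40 °C → 0 °C
Reagents that add atoms: chloromethyl methyl ether, COCCl
Why: Williamson etherification of the disodium diphenoxide: the phenoxide para to bromine (future O5) is the more basic and is unhindered, so it should take the single equivalent of alkylating agent ahead of the bromine-flanked phenoxide (future O8a).

**Step 3**
Reactants: 3 2-bromo-3-methoxy-5-(methoxymethoxy)phenol
Product: 4 2-bromo-1-(1-ethoxyethoxy)-3-methoxy-5-(methoxymethoxy)benzene
Conditions: ethyl vinyl ether (3 equiv), PPTS (5 mol%), CH2Cl2, 0 °C → rt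
Reagents that add atoms: ethyl vinyl ether, C=COCC
Why: Acid-catalysed addition of the remaining phenol to the enol ether (acetal formation) leaves the methoxymethyl ether intact and puts on O8a a second acetal that directs metalation and is far more acid-labile than the one on O5.

**Step 4**
Reactants: 4 2-bromo-1-(1-ethoxyethoxy)-3-methoxy-5-(methoxymethoxy)benzene; 5 vinylboronic acid pinacol ester; 6 2-bromopropene
Product: 9 2-[(2R)-1-[2-(1-ethoxyethoxy)-6-methoxy-4-(methoxymethoxy)phenyl]-3-methylbut-3-en-2-yl]-4,4,5,5-tetramethyl-1,3,2-dioxaborolane, via isopropenyllithium 7 (not isolated), via lithium isopropenyl(vinyl)borate 8 (not isolated)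
Conditions: 6, t-BuLi (2 equiv), Et2O, −78 °C; 5, −78 °C → rt; solvent change to THF; 4, Pd(OAc)2 (3 mol%), (S,S)-1,1′-bis(diphenylphosphino)-2,2′-bis[(R)-α-(dimethylamino)benzyl]ferrocene (MandyPhos, 3.6 mol%) or its antipode, KO3SCF3 (2 equiv), 60 °C
Reagents that add atoms: none
Why: Zerovalent palladium inserts into the C8–Br bond of 4, bromide is removed as KBr, and the resulting arylpalladium species of divalent palladium binds the unsubstituted vinyl group of borate 8; this triggers an anti 1,2-shift of isopropenyl from boron to C2'' with palladium arriving on C1'', and reductive elimination forms C8–C1''. The closest known reaction type is the enantioselective conjunctive cross-coupling of bis(alkenyl)borates with aryl electrophiles to give α-chiral allylic boronates. No ring is closed. The one new stereocentre, C2'', is set by the chiral bisphosphine, which selects the face of the bound vinyl group. Two selectivities are needed: the roles of the two alkenyl groups, secured by sterics (the α-substituted isopropenyl binds palladium poorly and migrates, the vinyl accepts), and conjunctive coupling over direct alkenyl transfer, secured by the chelating ligand and by halide removal with KO3SCF3. The acetals on O5 and O8a and the O7 methyl ether are spectators.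

**Step 5**
Reactants: 9 the (R)-allylic boronate
Product: 11 2-[(2R)-2-{[2-(1-ethoxyethoxy)-6-methoxy-4-(methoxymethoxy)phenyl]methyl}-3-methylbut-3-en-1-yl]-4,4,5,5-tetramethyl-1,3,2-dioxaborolane, via chloromethyl borate 10 (not isolated)
Conditions: BrCH2Cl (2.5 equiv), n-BuLi (2.0 equiv), THF, −78 °C → rt
Reagents that add atoms: bromochloromethane, ClCBr
Why: Matteson homologation: chloromethyllithium made in the flask adds to boron and C2'' of borate 10 migrates to the CH2 carbon with loss of chloride, a 1,2-shift with retention at the migrating carbon, so C3'' is installed without touching the C2'' configuration.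

**Step 6**
Reactants: 11 the homologated (R)-boronate; 12 1-bromo-2-methylprop-1-ene
Product: 16 1-(1-ethoxyethoxy)-3-methoxy-5-(methoxymethoxy)-2-[(2R)-5-methyl-2-(prop-1-en-2-yl)hex-4-en-1-yl]benzene, via 2-methylprop-1-enyllithium 13 (not isolated), via alkenyl borate 14 (not isolated), via iodoalkyl boronate 15 (not isolated)
Conditions: 12, t-BuLi (2 equiv per 12), THF, −78 °C; 11, −78 °C; I2, THF, −78 °C; NaOMe, MeOH, −78 °C → rt
Reagents that add atoms: none
Why: Zweifel olefination: the alkenyllithium forms borate 14, iodine activates its alkene so that C3'' migrates from boron to the alkenyl carbon to give 15, and methoxide triggers anti elimination of boron and iodine to the C4''=C5'' alkene; C2'' is not involved and the trisubstituted alkene has no geometry to control.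

**Step 7**
Reactants: 17 2,6-dihydroxybenzaldehyde
Product: 18 2,6-bis(methoxymethoxy)benzaldehyde
Conditions: NaH (2.5 equiv), MOMCl (2.5 equiv), DMF, 0 °C → rt
Reagents that add atoms: chloromethyl methyl ether, COCCl
Why: Williamson etherification of both phenoxides masks the ring B hydroxyls as acetals that survive organolithium reagents and fall in the last step.

**Step 8**
Reactants: 18 2,6-bis(methoxymethoxy)benzaldehyde
Product: 19 (E)-3-[2,6-bis(methoxymethoxy)phenyl]-N-methoxy-N-methylprop-2-enamide
Conditions: (EtO)2P(O)CH2C(O)N(OMe)Me (1.2 equiv), NaH (1.2 equiv), THF, 0 °C → rt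
Reagents that add atoms: diethyl [2-(methoxy(methyl)amino)-2-oxoethyl]phosphonate, CCOP(=O)(CC(=O)N(C)OC)OCC
Why: Horner–Wadsworth–Emmons olefination with the stabilised phosphonate anion should give the (E)-unsaturated Weinreb amide.

**Step 9**
Reactants: 16 the lavandulyl arene; 19 the unsaturated Weinreb amide
Product: 22 (E)-3-[2,6-bis(methoxymethoxy)phenyl]-1-[2-hydroxy-4-methoxy-6-(methoxymethoxy)-3-[(2R)-5-methyl-2-(prop-1-en-2-yl)hex-4-en-1-yl]phenyl]prop-2-en-1-one, via aryllithium 20 (not isolated), via ethoxyethyl-protected chalcone 21 (not isolated)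
Conditions: n-BuLi (1.2 equiv), THF, 0 °C; 19, −78 °C → 0 °C; NH4Cl aq; then PPTS (0.2 equiv), EtOH, rt
Reagents that add atoms: none
Why: Directed ortho-metalation should occur at C4a, the only site flanked by two acetal oxygens (O5 and O8a), and the aryllithium adds 1,2 to the Weinreb amide to give a chelated adduct that releases the enone only on work-up (Weinreb ketone synthesis); pyridinium tosylate in ethanol then exchanges off the 1-ethoxyethyl acetal alone, freeing O8a–H while the methoxymethyl ethers stay.

**Step 10**
Reactants: 22 the 2'-hydroxychalcone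
Product: 23 (2S)-2-[2,6-bis(methoxymethoxy)phenyl]-7-methoxy-5-(methoxymethoxy)-8-[(2R)-5-methyl-2-(prop-1-en-2-yl)hex-4-en-1-yl]-2,3-dihydro-4H-chromen-4-one
Conditions: 1-[3,5-bis(trifluoromethyl)phenyl]-3-(6′-methoxycinchonan-9-yl)thiourea (10 mol%) of the 9-epi-quinidine or 9-epi-quinine series (the pseudoenantiomer that furnishes (2S)-23), toluene, 0 °C → rt
Reagents that add atoms: none
Why: Enantioselective intramolecular oxa-Michael addition (asymmetric chalcone-to-flavanone cyclisation) under bifunctional cinchona thiourea catalysis: the quinuclidine activates the O8a phenol and the thiourea the enone, so O8a adds to one face of C2 under catalyst control with no influence from remote C2'', and since O5 is still an acetal ring C can close only through O8a.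

**Step 11**
Reactants: 23 the protected (2S)-flavanone
Product: 24 exiguaflavanone B
Conditions: HCl (3 M aq), MeOH/THF, rt
Reagents that add atoms: none
Why: Acid-catalysed acetal exchange with methanol removes the three methoxymethyl ethers, the one on O5 assisted by the neighbouring carbonyl; the lavandulyl group sits between the O7 methyl ether and O1 and has no free ortho hydroxyl to add to its alkenes, and dilute acid at room temperature should leave C2 and the alkenes untouched.

**Compound list**
1 | 5-methoxyresorcinol | COc1cc(O)cc(O)c1 | starting material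
2 | 4-bromo-5-methoxybenzene-1,3-diol | COc1cc(O)cc(O)c1Br | intermediate
3 | 2-bromo-3-methoxy-5-(methoxymethoxy)phenol | COCOc1cc(O)c(Br)c(OC)c1 | intermediate
4 | 2-bromo-1-(1-ethoxyethoxy)-3-methoxy-5-(methoxymethoxy)benzene | CCOC(C)Oc1cc(OCOC)cc(OC)c1Br | intermediate
5 | vinylboronic acid pinacol ester | C=CB1OC(C)(C)C(C)(C)O1 | starting material
6 | 2-bromopropene | C=C(C)Br | starting material
7 | isopropenyllithium (formed in the flask) | [Li]C(C)=C | intermediate
8 | lithium isopropenyl(vinyl)(pinacolato)borate (formed in the flask) | [Li+].C=C[B-]1(C(C)=C)OC(C)(C)C(C)(C)O1 | intermediate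
9 | 2-[(2R)-1-[2-(1-ethoxyethoxy)-6-methoxy-4-(methoxymethoxy)phenyl]-3-methylbut-3-en-2-yl]-4,4,5,5-tetramethyl-1,3,2-dioxaborolane | C=C(C)[C@H](B1OC(C)(C)C(C)(C)O1)Cc1c(OC)cc(OCOC)cc1OC(C)OCC | intermediate
10 | lithium chloromethyl borate of 9 (formed in the flask) | [Li+].C=C(C)[C@H]([B-]1(CCl)OC(C)(C)C(C)(C)O1)Cc1c(OC)cc(OCOC)cc1OC(C)OCC | intermediate
11 | 2-[(2R)-2-{[2-(1-ethoxyethoxy)-6-methoxy-4-(methoxymethoxy)phenyl]methyl}-3-methylbut-3-en-1-yl]-4,4,5,5-tetramethyl-1,3,2-dioxaborolane | C=C(C)[C@H](CB1OC(C)(C)C(C)(C)O1)Cc1c(OC)cc(OCOC)cc1OC(C)OCC | intermediate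
12 | 1-bromo-2-methylprop-1-ene | CC(C)=CBr | starting material
13 | 2-methylprop-1-enyllithium (formed in the flask) | [Li]C=C(C)C | intermediate
14 | lithium (2-methylprop-1-enyl) borate of 11 (formed in the flask) | [Li+].C=C(C)[C@H](C[B-]1(C=C(C)C)OC(C)(C)C(C)(C)O1)Cc1c(OC)cc(OCOC)cc1OC(C)OCC | intermediate
15 | β-iodoalkyl boronate from 14, epimers at the boron-bearing carbon (formed in the flask) | C=C(C)[C@H](CC(B1OC(C)(C)C(C)(C)O1)C(C)(C)I)Cc1c(OC)cc(OCOC)cc1OC(C)OCC | intermediate
16 | 1-(1-ethoxyethoxy)-3-methoxy-5-(methoxymethoxy)-2-[(2R)-5-methyl-2-(prop-1-en-2-yl)hex-4-en-1-yl]benzene | C=C(C)[C@H](CC=C(C)C)Cc1c(OC)cc(OCOC)cc1OC(C)OCC | intermediate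
17 | 2,6-dihydroxybenzaldehyde | O=Cc1c(O)cccc1O | starting material
18 | 2,6-bis(methoxymethoxy)benzaldehyde | O=Cc1c(OCOC)cccc1OCOC | intermediate
19 | (E)-3-[2,6-bis(methoxymethoxy)phenyl]-N-methoxy-N-methylprop-2-enamide | CON(C)C(=O)/C=C/c1c(OCOC)cccc1OCOC | intermediate
20 | C4a-lithiated 16 (formed in the flask) | C=C(C)[C@H](CC=C(C)C)Cc1c(OC)cc(OCOC)c([Li])c1OC(C)OCC | intermediate
21 | O8a-(1-ethoxyethyl) ether of chalcone 22 (formed in the flask) | C=C(C)[C@H](CC=C(C)C)Cc1c(OC)cc(OCOC)c(C(=O)/C=C/c2c(OCOC)cccc2OCOC)c1OC(C)OCC | intermediate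
22 | (E)-3-[2,6-bis(methoxymethoxy)phenyl]-1-[2-hydroxy-4-methoxy-6-(methoxymethoxy)-3-[(2R)-5-methyl-2-(prop-1-en-2-yl)hex-4-en-1-yl]phenyl]prop-2-en-1-one | C=C(C)[C@H](CC=C(C)C)Cc1c(OC)cc(OCOC)c(C(=O)/C=C/c2c(OCOC)cccc2OCOC)c1O | intermediate
23 | (2S)-2-[2,6-bis(methoxymethoxy)phenyl]-7-methoxy-5-(methoxymethoxy)-8-[(2R)-5-methyl-2-(prop-1-en-2-yl)hex-4-en-1-yl]-2,3-dihydro-4H-chromen-4-one | C=C(C)[C@H](CC=C(C)C)Cc1c(OC)cc(OCOC)c2c1O[C@H](c1c(OCOC)cccc1OCOC)CC2=O | intermediate
24 | exiguaflavanone B, (2S)-2-(2,6-dihydroxyphenyl)-5-hydroxy-7-methoxy-8-[(2R)-5-methyl-2-(prop-1-en-2-yl)hex-4-en-1-yl]-2,3-dihydro-4H-chromen-4-one | C=C(C)[C@H](CC=C(C)C)Cc1c(OC)cc(O)c2c1O[C@H](c1c(O)cccc1O)CC2=O | target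

**Step count.** Total: 11 steps. Longest linear sequence: 9 steps (steps 1–6 and 9–11); steps 7 and 8 are a two-step side branch.

**Steps most likely to fail**

Step 4. Insertion of palladium into the doubly ortho-oxygenated, electron-rich C8–Br bond may be slow, so that the borate decomposes or transfers an alkenyl group directly, and facial control at C2'' may be incomplete. The fallback sets out from 4 and comes back at 16, giving up the three-component assembly for a chiral-pool side chain. (S)-Lavandulol F1, from lipase resolution of commercial racemic lavandulol, is converted with I2, PPh3 and imidazole into (S)-lavandulyl iodide F2. Iodine–lithium exchange (t-BuLi, Et2O, −78 °C) followed by ZnCl2 gives (S)-lavandulylzinc chloride F3. Negishi coupling of F3 with 4 (Pd(OAc)2, CPhos, THF, rt) forms C8–C1'' and gives 16 directly.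

Step 10. Facial selection in the C–O bond formation may be poor for a chalcone whose β-carbon carries a doubly ortho-substituted aryl group, or the selectivity may erode through reversible ring opening. The fallback sets out from 22 and comes back at 23. Closure without facial control (NaOAc, EtOH, reflux) gives 23 together with its C2 epimer, the (2R)-flavanone F4. Asymmetric transfer hydrogenation of the mixture (Cp*RhCl[(R,R)-TsDPEN] or its antipode, HCO2H/Et3N, EtOAc), with the catalyst antipode chosen so that the (2R) series reacts faster, reduces F4 to the cis-flavan-4-ol F5 in a kinetic resolution. Unreduced 23 is separated from F5 by chromatography.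

Step 2. Alkylation may occur on the wrong phenoxide or on both, because chloromethyl methyl ether is small and reactive. The fallback sets out from 2 and comes back at 4, replacing electronic discrimination by steric discrimination and a protecting-group exchange. i-Pr3SiCl and imidazole (DMF, 0 °C) silylate the unhindered hydroxyl para to bromine to give 2-bromo-3-methoxy-5-(triisopropylsilyloxy)phenol F6. Ethyl vinyl ether with PPTS converts the remaining hydroxyl into the 1-ethoxyethyl acetal, giving the silyl ether F7. Bu4NF (THF, 0 °C) frees O5 to give 4-bromo-3-(1-ethoxyethoxy)-5-methoxyphenol F8, and NaH with chloromethyl methyl ether then gives 4.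

**Further compounds**
F1 | step 4 | (S)-lavandulol, (2S)-5-methyl-2-(prop-1-en-2-yl)hex-4-en-1-ol | C=C(C)[C@H](CC=C(C)C)CO
F2 | step 4 | (S)-lavandulyl iodide, (5S)-6-iodo-2-methyl-5-(prop-1-en-2-yl)hex-2-ene | C=C(C)[C@H](CC=C(C)C)CI
F3 | step 4 | (S)-lavandulylzinc chloride | C=C(C)[C@H](CC=C(C)C)C[Zn]Cl
F4 | step 10 | (2R)-2-[2,6-bis(methoxymethoxy)phenyl]-7-methoxy-5-(methoxymethoxy)-8-[(2R)-5-methyl-2-(prop-1-en-2-yl)hex-4-en-1-yl]-2,3-dihydro-4H-chromen-4-one | C=C(C)[C@H](CC=C(C)C)Cc1c(OC)cc(OCOC)c2c1O[C@@H](c1c(OCOC)cccc1OCOC)CC2=O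
F5 | step 10 | (2R,4R)-2-[2,6-bis(methoxymethoxy)phenyl]-7-methoxy-5-(methoxymethoxy)-8-[(2R)-5-methyl-2-(prop-1-en-2-yl)hex-4-en-1-yl]-3,4-dihydro-2H-chromen-4-ol (cis) | C=C(C)[C@H](CC=C(C)C)Cc1c(OC)cc(OCOC)c2c1O[C@@H](c1c(OCOC)cccc1OCOC)C[C@H]2O
F6 | step 2 | 2-bromo-3-methoxy-5-(triisopropylsilyloxy)phenol | COc1cc(O[Si](C(C)C)(C(C)C)C(C)C)cc(O)c1Br
F7 | step 2 | [4-bromo-3-(1-ethoxyethoxy)-5-methoxyphenoxy]triisopropylsilane | CCOC(C)Oc1cc(O[Si](C(C)C)(C(C)C)C(C)C)cc(OC)c1Br
F8 | step 2 | 4-bromo-3-(1-ethoxyethoxy)-5-methoxyphenol | CCOC(C)Oc1cc(O)cc(OC)c1Br
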